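Ring C of the flavanone half (O1–C2–C3–C4(=O)–C4a=C8a) is a benzo-fused 2,3-dihydro-4H-pyran-4-one, the product type of an aldehyde–oxydiene cyclocondensation. The route therefore cuts C2–C3 and O1–C8a. The precursor is the enol silane of an aryl methyl ketone whose ring A carries fluorine at C8a (ortho to the C4 carbonyl, meta to the C5 and C7 ethers) and the protected apigenin unit at C8. In one operation a catalyst-controlled Mukaiyama aldol addition to 4-(benzyloxy)benzaldehyde sets C2 and the aldolate oxygen displaces fluoride at C8a, which closes ring C and fixes the 8-aryl regiochemistry.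

Key step: step 9

Assumption: the target structure leaves the configuration of the 8,8''-biaryl axis open, so the route controls only C2 (S) and accepts the axis as it forms.

Step 1
Reactants: 1 apigenin
Product: 2 5,7,4'-tri-O-benzylapigenin
Conditions: BnBr (4 equiv), K2CO3, Bu4NI (cat.), DMF, 80 °C
Reagents that add atoms: benzyl bromide, BrCc1ccccc1
Why: Williamson ether synthesis; excess benzyl bromide and K2CO3 in hot DMF should also alkylate the hydrogen-bonded 5-OH, so all three phenols end as benzyl ethers.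

Step 2
Reactants: 2 5,7,4'-tri-O-benzylapigenin
Product: 3 8-iodo-5,7,4'-tri-O-benzylapigenin
Conditions: N-iodosuccinimide (1.1 equiv), CF3CO2H (cat.), MeCN–CH2Cl2, 0 °C to rt
Reagents that add atoms: N-iodosuccinimide, O=C1CCC(=O)N1I
Why: Electrophilic aromatic iodination; ring A is the most electron-rich ring and, with O5 alkylated, C8 (between O1 and one benzyloxy group) should be attacked in preference to C6 (between two benzyloxy groups).

Step 3
Reactants: 3 8-iodo-5,7,4'-tri-O-benzylapigenin
Product: 4 5,7,4'-tri-O-benzylapigenin-8-boronic acid pinacol ester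
Conditions: B2pin2, PdCl2(dppf) (5 mol%), KOAc, 1,4-dioxane, 90 °C
Reagents that add atoms: bis(pinacolato)diboron, CC1(C)OB(B2OC(C)(C)C(C)(C)O2)OC1(C)C
Why: Miyaura borylation of an aryl iodide; KOAc is too weak a base to start a Suzuki homocoupling of the product.

Step 4
Reactants: 5 5-fluorobenzene-1,3-diol
Product: 6 1,3-bis(benzyloxy)-5-fluorobenzene
Conditions: BnBr (2.3 equiv), K2CO3, DMF, 50 °C
Reagents that add atoms: benzyl bromide, BrCc1ccccc1
Why: Williamson ether synthesis of two unhindered phenols.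

Step 5
Reactants: 6 1,3-bis(benzyloxy)-5-fluorobenzene
Product: 8 1,5-bis(benzyloxy)-3-fluoro-2-iodobenzene, via aryllithium 7 (not isolated)
Conditions: lithium 2,2,6,6-tetramethylpiperidide (LiTMP, 1.15 equiv), THF, −78 °C; then I2, −78 to −40 °C; aq. Na2S2O3
Reagents that add atoms: iodine, II; lithium 2,2,6,6-tetramethylpiperidide, [Li]N1C(C)(C)CCCC1(C)C (its lithium is carried only by intermediate 7)
Why: Directed ortho-metalation at the C–H flanked by fluorine and a benzyloxy group, the most acidic ring position, by a hindered amide base that should leave the benzylic CH2 groups alone, followed by iodinolysis of the aryllithium.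

Step 6
Reactants: 8 1,5-bis(benzyloxy)-3-fluoro-2-iodobenzene
Product: 10 1-[4,6-bis(benzyloxy)-2-fluoro-3-iodophenyl]ethan-1-one, via iodoaryllithium 9 (not isolated)
Conditions: LiTMP (1.1 equiv), THF, −78 °C (8 added to the base); then MeC(O)N(OMe)Me, −78 to 0 °C; 1 M HCl
Reagents that add atoms: N-methoxy-N-methylacetamide, CC(=O)N(C)OC; lithium 2,2,6,6-tetramethylpiperidide, [Li]N1C(C)(C)CCCC1(C)C (its lithium is carried only by intermediate 9)
Why: Second directed ortho-metalation at the remaining C–H between fluorine and a benzyloxy group (an amide base does not undergo iodine–lithium exchange), then acylation by a Weinreb amide, which stops at the ketone stage.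

Step 7
Reactants: 4 5,7,4'-tri-O-benzylapigenin-8-boronic acid pinacol ester; 10 1-[4,6-bis(benzyloxy)-2-fluoro-3-iodophenyl]ethan-1-one
Product: 11 8-[3-acetyl-4,6-bis(benzyloxy)-2-fluorophenyl]-5,7-bis(benzyloxy)-2-[4-(benzyloxy)phenyl]-4H-chromen-4-one
Conditions: Pd(OAc)2 (5 mol%), SPhos (10 mol%), K3PO4, toluene–H2O (10:1), 100 °C
Reagents that add atoms: none
Why: Suzuki–Miyaura coupling; the dialkylbiarylphosphine SPhos is suited to biaryls with four ortho substituents, and the C–F bond and the ketone should be inert to zerovalent palladium under these conditions.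

Step 8
Reactants: 11 8-[3-acetyl-4,6-bis(benzyloxy)-2-fluorophenyl]-5,7-bis(benzyloxy)-2-[4-(benzyloxy)phenyl]-4H-chromen-4-one
Product: 12 trimethylsilyl enol ether of 11
Conditions: Me3SiOTf (1.5 equiv), Et3N, CH2Cl2, 0 °C; cold aq. NaHCO3 wash, used crude
Reagents that add atoms: trimethylsilyl trifluoromethanesulfonate, C[Si](C)(C)OS(=O)(=O)C(F)(F)F
Why: Soft enolisation of the methyl ketone (silyl triflate and amine) gives the only possible enol silane; the non-enolisable flavone carbonyl is at most silylated reversibly.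

Step 9
Reactants: 12 trimethylsilyl enol ether of 11; 13 4-(benzyloxy)benzaldehyde
Product: 17 (2S)-5,7-bis(benzyloxy)-2-[4-(benzyloxy)phenyl]-8-{5,7-bis(benzyloxy)-2-[4-(benzyloxy)phenyl]-4-oxo-4H-chromen-8-yl}chroman-4-one, via trichlorosilyl aldolate 14 (not isolated), via (S)-aldol 15 (not isolated), via potassium aldolate 16 (not isolated)
Conditions: 13 (1.05 equiv), SiCl4 (1.5 equiv), binaphthyldiamine-derived bisphosphoramide (10 mol%, the antipode that directs Si-face attack, assigned on the enol silane of 2'-fluoroacetophenone as a model), iPr2NEt (10 mol%), CH2Cl2, −78 °C; then cold aq. KF/KH2PO4, phase separation, solvent exchange to THF without purification; then KN(SiMe3)2 (1.05 equiv), THF, −78 to −20 °C; AcOH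
Reagents that add atoms: silicon tetrachloride, Cl[Si](Cl)(Cl)Cl (its SiCl3 group is carried only by intermediate 14); potassium bis(trimethylsilyl)amide, C[Si](C)(C)N([K])[Si](C)(C)C (its potassium is carried only by intermediate 16); none of their atoms remains in 17
Why: The chiral phosphoramide-bound chlorosilyl cation formed from SiCl4 activates the aldehyde, and enol silane 12 adds to its Si face (catalytic enantioselective Mukaiyama aldol addition), which gives 14 and, after the fluoride quench, the (S)-aldol 15. Deprotonation gives alkoxide 16, whose oxygen adds to C8a of the vinylogous acyl fluoride C4(=O)–C4a=C8a–F and expels fluoride (intramolecular SNAr through a Meisenheimer anion stabilised by the C4 carbonyl). The closest known reaction type is the Mukaiyama aldol and cyclisation sequence that turns Danishefsky-type dienes and aldehydes into 2,3-dihydro-4H-pyran-4-ones, here with the aromatic C4a=C8a bond in the role of the enol ether and fluoride as the leaving group. Ring C closes by a 6-endo-trig addition–elimination with respect to C4a=C8a (6-exo-trig with respect to C8a=C8). C2 is set by the catalyst in the aldol stage and no bond to it is made or broken in the ring closure, so S in 15 becomes 2S in 17. The step needs ring closure to outrun retro-aldol cleavage and dehydration of 16, which low temperature, one equivalent of base and a fluorine ortho to the carbonyl and meta to both ether oxygens should secure; closure can only occur at C8a because C5 carries a benzyl ether, so no 6-aryl isomer can form.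

Step 10
Reactants: 17 (2S)-5,7-bis(benzyloxy)-2-[4-(benzyloxy)phenyl]-8-{5,7-bis(benzyloxy)-2-[4-(benzyloxy)phenyl]-4-oxo-4H-chromen-8-yl}chroman-4-one
Product: 18 (2S)-5,7-dihydroxy-2-(4-hydroxyphenyl)-8-[5,7-dihydroxy-2-(4-hydroxyphenyl)-4-oxo-4H-chromen-8-yl]chroman-4-one (CNP0339995.1)
Conditions: H2 (1 atm), 10% Pd/C, THF–MeOH, rt
Reagents that add atoms: none
Why: Hydrogenolysis of six benzyl aryl ethers under neutral conditions; no bond to C2 is touched and no acid or base is present that could open ring C, so the 2S centre is kept.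

Compound list
1 | apigenin | O=c1cc(-c2ccc(O)cc2)oc2cc(O)cc(O)c12 | starting material
2 | 5,7,4'-tri-O-benzylapigenin | O=c1cc(-c2ccc(OCc3ccccc3)cc2)oc2cc(OCc3ccccc3)cc(OCc3ccccc3)c12 | intermediate
3 | 8-iodo-5,7,4'-tri-O-benzylapigenin | O=c1cc(-c2ccc(OCc3ccccc3)cc2)oc2c(I)c(OCc3ccccc3)cc(OCc3ccccc3)c12 | intermediate
4 | 5,7,4'-tri-O-benzylapigenin-8-boronic acid pinacol ester | O=c1cc(-c2ccc(OCc3ccccc3)cc2)oc2c(B3OC(C)(C)C(C)(C)O3)c(OCc3ccccc3)cc(OCc3ccccc3)c12 | intermediate
5 | 5-fluorobenzene-1,3-diol | Oc1cc(O)cc(F)c1 | starting material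
6 | 1,3-bis(benzyloxy)-5-fluorobenzene | Fc1cc(OCc2ccccc2)cc(OCc2ccccc2)c1 | intermediate
7 | 2,4-bis(benzyloxy)-6-fluorophenyllithium (not isolated) | [Li]c1c(F)cc(OCc2ccccc2)cc1OCc1ccccc1 | intermediate
8 | 1,5-bis(benzyloxy)-3-fluoro-2-iodobenzene | Ic1c(F)cc(OCc2ccccc2)cc1OCc1ccccc1 | intermediate
9 | 4,6-bis(benzyloxy)-2-fluoro-3-iodophenyllithium (not isolated) | [Li]c1c(F)c(I)c(OCc2ccccc2)cc1OCc1ccccc1 | intermediate
10 | 1-[4,6-bis(benzyloxy)-2-fluoro-3-iodophenyl]ethan-1-one | CC(=O)c1c(F)c(I)c(OCc2ccccc2)cc1OCc1ccccc1 | intermediate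
11 | 8-[3-acetyl-4,6-bis(benzyloxy)-2-fluorophenyl]-5,7-bis(benzyloxy)-2-[4-(benzyloxy)phenyl]-4H-chromen-4-one | CC(=O)c1c(F)c(-c2c(OCc3ccccc3)cc(OCc3ccccc3)c3c(=O)cc(-c4ccc(OCc5ccccc5)cc4)oc23)c(OCc2ccccc2)cc1OCc1ccccc1 | intermediate
12 | trimethylsilyl enol ether of 11 | C=C(O[Si](C)(C)C)c1c(F)c(-c2c(OCc3ccccc3)cc(OCc3ccccc3)c3c(=O)cc(-c4ccc(OCc5ccccc5)cc4)oc23)c(OCc2ccccc2)cc1OCc1ccccc1 | intermediate
13 | 4-(benzyloxy)benzaldehyde | O=Cc1ccc(OCc2ccccc2)cc1 | starting material
14 | trichlorosilyl ether of the (S)-aldol (not isolated) | O=C(C[C@H](O[Si](Cl)(Cl)Cl)c1ccc(OCc2ccccc2)cc1)c1c(F)c(-c2c(OCc3ccccc3)cc(OCc3ccccc3)c3c(=O)cc(-c4ccc(OCc5ccccc5)cc4)oc23)c(OCc2ccccc2)cc1OCc1ccccc1 | intermediate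
15 | (S)-aldol, 8-{4,6-bis(benzyloxy)-3-[(3S)-3-(4-benzyloxyphenyl)-3-hydroxypropanoyl]-2-fluorophenyl}-5,7-bis(benzyloxy)-2-[4-(benzyloxy)phenyl]-4H-chromen-4-one (not isolated) | O=C(C[C@H](O)c1ccc(OCc2ccccc2)cc1)c1c(F)c(-c2c(OCc3ccccc3)cc(OCc3ccccc3)c3c(=O)cc(-c4ccc(OCc5ccccc5)cc4)oc23)c(OCc2ccccc2)cc1OCc1ccccc1 | intermediate
16 | potassium alkoxide of 15 (not isolated) | O=C(C[C@H]([O-])c1ccc(OCc2ccccc2)cc1)c1c(F)c(-c2c(OCc3ccccc3)cc(OCc3ccccc3)c3c(=O)cc(-c4ccc(OCc5ccccc5)cc4)oc23)c(OCc2ccccc2)cc1OCc1ccccc1.[K+] | intermediate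
17 | (2S)-5,7-bis(benzyloxy)-2-[4-(benzyloxy)phenyl]-8-{5,7-bis(benzyloxy)-2-[4-(benzyloxy)phenyl]-4-oxo-4H-chromen-8-yl}chroman-4-one | O=C1C[C@@H](c2ccc(OCc3ccccc3)cc2)Oc2c1c(OCc1ccccc1)cc(OCc1ccccc1)c2-c1c(OCc2ccccc2)cc(OCc2ccccc2)c2c(=O)cc(-c3ccc(OCc4ccccc4)cc3)oc12 | intermediate
18 | (2S)-5,7-dihydroxy-2-(4-hydroxyphenyl)-8-[5,7-dihydroxy-2-(4-hydroxyphenyl)-4-oxo-4H-chromen-8-yl]chroman-4-one (CNP0339995.1) | O=C1C[C@@H](c2ccc(O)cc2)Oc2c1c(O)cc(O)c2-c1c(O)cc(O)c2c(=O)cc(-c3ccc(O)cc3)oc12 | target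

Total step count: 10. Longest linear sequence: 7 steps (steps 1, 2, 3, 7, 8, 9, 10).

Steps most likely to fail

Step 9. Retro-aldol cleavage and dehydration of the potassium aldolate may outrun the ring closure at the hindered C8a, which would erode the enantiomeric purity or divert material to the chalcone. The flavone carbonyl may also slow the aldol stage by competing for the silicon Lewis acid. The fallback closes ring C at the other C–O bond (O1–C2) and sets out from 11. Acetohydroxamic acid and K2CO3 in DMSO at 80 °C replace the fluorine by a hydroxyl group and give 8-[3-acetyl-4,6-bis(benzyloxy)-2-hydroxyphenyl]-5,7-bis(benzyloxy)-2-[4-(benzyloxy)phenyl]-4H-chromen-4-one F1. Me3SiOTf (2.5 equiv) and Et3N convert it into the aryl silyl ether and enol silane, the bis(trimethylsilyl) derivative of F1 F2. The same SiCl4/bisphosphoramide aldol addition to 13, now with the antipodal catalyst (Re-face attack) and the aqueous KF quench, gives the (R)-aldol with a free C8a phenol F3. A Mitsunobu cyclisation (PPh3, diisopropyl azodicarboxylate, THF, 0 °C) then forms O1–C2 with inversion at C2, and the route is rejoined at 17.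

Step 7. Protodeboronation of the doubly ortho-oxygenated boronate 4 and slow transmetalation in a coupling that builds a biaryl with four ortho substituents may leave 10 unconsumed. The fallback sets out from 3: zinc insertion (Zn dust, LiCl, THF, 50 °C) gives [5,7-bis(benzyloxy)-2-(4-benzyloxyphenyl)-4-oxo-4H-chromen-8-yl]zinc iodide F4, and a Negishi coupling with 10 (Pd(OAc)2, SPhos, THF, 60 °C), which needs no base and tolerates the ketone, rejoins the route at 11.

Step 10. Over-reduction (hydrogenolysis of the benzylic C2–O1 bond of ring C, saturation of the flavone C2''=C3'' bond) or incomplete cleavage of the hindered 5-O-benzyl ethers may accompany the hydrogenolysis. The fallback sets out from 17 and cleaves all six benzyl ethers without hydrogen, by BCl3 with pentamethylbenzene as cation scavenger in CH2Cl2 at −78 °C, which leads directly to 18.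

Further compounds
F1 | step 9 | 8-[3-acetyl-4,6-bis(benzyloxy)-2-hydroxyphenyl]-5,7-bis(benzyloxy)-2-[4-(benzyloxy)phenyl]-4H-chromen-4-one | CC(=O)c1c(O)c(-c2c(OCc3ccccc3)cc(OCc3ccccc3)c3c(=O)cc(-c4ccc(OCc5ccccc5)cc4)oc23)c(OCc2ccccc2)cc1OCc1ccccc1
F2 | step 9 | bis(trimethylsilyl) derivative of F1 (aryl silyl ether and enol silane) | C=C(O[Si](C)(C)C)c1c(O[Si](C)(C)C)c(-c2c(OCc3ccccc3)cc(OCc3ccccc3)c3c(=O)cc(-c4ccc(OCc5ccccc5)cc4)oc23)c(OCc2ccccc2)cc1OCc1ccccc1
F3 | step 9 | (R)-aldol with a free C8a phenol, 8-{4,6-bis(benzyloxy)-3-[(3R)-3-(4-benzyloxyphenyl)-3-hydroxypropanoyl]-2-hydroxyphenyl}-5,7-bis(benzyloxy)-2-[4-(benzyloxy)phenyl]-4H-chromen-4-one | O=C(C[C@@H](O)c1ccc(OCc2ccccc2)cc1)c1c(O)c(-c2c(OCc3ccccc3)cc(OCc3ccccc3)c3c(=O)cc(-c4ccc(OCc5ccccc5)cc4)oc23)c(OCc2ccccc2)cc1OCc1ccccc1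
F4 | step 7 | [5,7-bis(benzyloxy)-2-(4-benzyloxyphenyl)-4-oxo-4H-chromen-8-yl]zinc iodide | I[Zn]c1c(OCc2ccccc2)cc(OCc2ccccc2)c2c(=O)cc(-c3ccc(OCc4ccccc4)cc3)oc12
F0 | step 10 | none | none
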